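**Retrosynthetic overview**
- Feature: in ring C the chain O1–C2(H)(ring B)–C3H2–C4(=O)–C4a is a β-aryloxy ketone. Its only stereocentre, C2, is benzylic and bound to O1, so it can pass through a cation stabilised by O1 and ring B. Cutting C2–C3 and tying C2 to the oxygen on C4 leads back to a cyclic enol acetal, a 4-methylidene-4H-1,3-benzodioxine.
- The acetal is cut at C2–O1, C2–O3 and the exocyclic C=CH2. Ring A arrives as a salicylic acid, ring B as an aldehyde, and the CH2 (later C3) comes from a titanium methylidene.
- The prenyl group is cut at C6–CH2. It comes from a [3,3] shift of an O5 1,1-dimethylallyl ether, for which C6 is the only open ortho carbon. O5 is freed by chelation-directed demethylation next to C4=O.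
- Ring order: rings A and B are bought, a temporary 1,3-dioxine ring is closed on ring A first, and ring C is made from it in the key step, which also sets C2.

Key step: step 3

Remark: the sense of induction of the chiral acid cannot be derived from precedent. The catalyst enantiomer is chosen as the one that leads to (2S); both are equally available, and the first experiment shows the sense.

Step 1
Reactants: 1 2-hydroxy-4,6-dimethoxybenzoic acid; 2 3,4,5-trimethoxybenzaldehyde
Product: 4 rac-5,7-dimethoxy-2-(3,4,5-trimethoxyphenyl)-4H-1,3-benzodioxin-4-one, via bis(trimethylsilyl) salicylate 3 (not isolated)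
Conditions: (Me3Si)2NH, CH2Cl2, rt to 40 °C, volatiles removed; 2, TMSOTf (0.2 equiv), CH2Cl2, −78 → −20 °C; pyridine quench
Reagents that add atoms: hexamethyldisilazane, C[Si](C)(C)N[Si](C)(C)C (its Me3Si groups are found in 3 only, none in 4)
Why: TMSOTf-catalysed silyl acetalisation, the standard entry to 1,3-dioxan-4-ones from hydroxy acids: the silylated aldehyde is captured in turn by the silyl ester and the aryl silyl ether, formation of (Me3Si)2O makes the condensation irreversible at low temperature, the electron-rich and decarboxylation-prone acid 1 never meets hot protic acid, and C2 arises racemic, which is harmless because it is erased in step 3.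

Step 2
Reactants: 4 rac-5,7-dimethoxy-2-(3,4,5-trimethoxyphenyl)-4H-1,3-benzodioxin-4-one
Product: 5 rac-5,7-dimethoxy-4-methylidene-2-(3,4,5-trimethoxyphenyl)-4H-1,3-benzodioxine
Conditions: Cp2TiMe2 (2.2 equiv), PhMe–THF, 65 °C, dark, Ar; hexane precipitation, basic Al2O3 (1 % Et3N in the eluent)
Reagents that add atoms: dimethyltitanocene Cp2TiMe2, C[Ti+2]C.c1cc[cH-]c1.c1cc[cH-]c1 (delivers the CH2)
Why: Petasis methylenation: thermolysis of Cp2TiMe2 gives Cp2Ti=CH2, which adds across the lactone C4=O to an oxatitanacyclobutane and cycloreverts to the enol ether, a non-basic olefination that is the usual way to 4-methylidene-1,3-dioxanes and leaves the C2 acetal and the aryl ethers alone.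

Step 3
Reactants: 5 rac-5,7-dimethoxy-4-methylidene-2-(3,4,5-trimethoxyphenyl)-4H-1,3-benzodioxine
Product: 7 (2S)-5,7-dimethoxy-2-(3,4,5-trimethoxyphenyl)chroman-4-one, via oxocarbenium enol ion pair 6 (not isolated)
Conditions: 3,3'-bis(2,4,6-triisopropylphenyl)-BINOL N-triflylphosphoramide (5 mol %, the enantiomer that delivers the 2S ketone), 4 Å MS, PhMe (0.02 M), −40 °C; cold filtration through SiO2
Reagents that add atoms: none
Why: Proposed new method: the acid protonates O3 and the C2–O3 bond breaks, which gives ion pair 6, a cation whose carbenium centre C2 is stabilised by O1 and ring B, whose other half is the neutral enol of the ortho-acyl aryl ether (still tied to O1 through ring A) and whose counter-ion is the chiral phosphoramidate; the enol carbon then bonds to C2 (new C2–C3 bond) and loss of the enol proton to the anion returns the catalyst. The closest known reaction types are the Petasis–Ferrier rearrangement of 4-methylidene-1,3-dioxanes with aluminium Lewis acids and the chiral phosphoric acid-catalysed Petasis–Ferrier-type shifts of hemiaminal vinyl ethers and of non-fused cyclic vinyl acetals; a benzo-fused, ketone-derived enol acetal and an aryloxy carbenium ion are new, and because both acetal oxygens are weakly basic the stronger N-triflylphosphoramide replaces a phosphoric acid. Ring C closes in the 6-(enolendo)-endo-trig mode, since C3=C4 of the enol and C2=O1 of the cation both end up inside the new six-membered ring. C2 is planar in 6, so both enantiomers of 5 meet in one intermediate, and the face of C2 that is attacked is set only by the anion, which should hold the cation by ion pairing and the enol by an O–H···O=P hydrogen bond inside the pocket of the two triisopropylphenyl groups. The step needs cleavage of C2–O3 rather than C2–O1 and C- rather than O-recombination, and the substrate secures both because the alternative events only regenerate 5 (the vinyl oxocarbenium ion from C2–O1 cleavage has no carbon nucleophile in reach), whereas C–C bond formation is made irreversible by the new C4=O group. Protonation at the methylidene carbon is likewise reversible as long as water is absent and feeds the keto tautomer of 6, so sieves, high dilution (against attack by ring A of a second molecule) and low temperature (against reopening of 7 at C2–O1) complete the design.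

Step 4
Reactants: 7 (2S)-5,7-dimethoxy-2-(3,4,5-trimethoxyphenyl)chroman-4-one
Product: 9 (2S)-5-hydroxy-7-methoxy-2-(3,4,5-trimethoxyphenyl)chroman-4-one, via O5-dichloroboryl chelate 8 (not isolated)
Conditions: BCl3 (1.2 equiv), CH2Cl2, −78 → −10 °C; H2O–THF, 0 °C
Reagents that add atoms: boron trichloride, ClB(Cl)Cl (boron and chlorine are found in 8 only, none in 9)
Why: Chelation-directed aryl methyl ether cleavage: BCl3 binds C4=O and only the peri O5 methoxy group can close a six-membered chelate, so chloride removes that methyl group by SN2 while the 7-methoxy and ring B methoxy groups are not activated at this temperature and stoichiometry, and the absence of base leaves the C2–O1 bond and thus C2 untouched.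

Step 5
Reactants: 9 (2S)-5-hydroxy-7-methoxy-2-(3,4,5-trimethoxyphenyl)chroman-4-one; 10 2-methylbut-3-yn-2-ol
Product: 12 (2S)-7-methoxy-5-[(2-methylbut-3-yn-2-yl)oxy]-2-(3,4,5-trimethoxyphenyl)chroman-4-one, via 2-methylbut-3-yn-2-yl trifluoroacetate 11 (not isolated)
Conditions: flask A: 10 (1.3 equiv), DBU (1.35 equiv), (CF3CO)2O (1.3 equiv), MeCN, −5 °C; cannulated into 9, DBU (1.1 equiv), CuCl2·2H2O (1 mol %), MeCN, −10 → 0 °C, Ar; cold aq. NaH2PO4 quench
Reagents that add atoms: trifluoroacetic anhydride, O=C(OC(=O)C(F)(F)F)C(F)(F)F (its acyl group is found in 11 only, none in 12)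
Why: Copper-catalysed propargylic etherification of a phenol: the copper acetylide of 11 loses trifluoroacetate to a copper allenylidene that is electrophilic at the tertiary carbon and takes up the O5 phenoxide, and a trifluoroacetate is preferred to a carbonate because it releases no alkoxide and uses up the DBU as the reaction runs, which together with the low temperature limits retro-oxa-Michael opening of ring C and so protects C2.

Step 6
Reactants: 12 (2S)-7-methoxy-5-[(2-methylbut-3-yn-2-yl)oxy]-2-(3,4,5-trimethoxyphenyl)chroman-4-one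
Product: 13 (2S)-7-methoxy-5-[(2-methylbut-3-en-2-yl)oxy]-2-(3,4,5-trimethoxyphenyl)chroman-4-one
Conditions: H2 (1 atm), Pd/CaCO3–Pb(OAc)2, quinoline, EtOAc, rt, stopped after one equivalent of H2
Reagents that add atoms: none
Why: Lindlar semi-hydrogenation: the poisoned palladium surface binds the terminal alkyne far better than the alkene formed, so uptake stops at the alkene, and the ketone, the benzylic C2–O1 bond and C2 are not affected under these neutral conditions.

Step 7
Reactants: 13 (2S)-7-methoxy-5-[(2-methylbut-3-en-2-yl)oxy]-2-(3,4,5-trimethoxyphenyl)chroman-4-one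
Product: 15 artoflavanone [(2S)-5-hydroxy-7-methoxy-6-(3-methylbut-2-en-1-yl)-2-(3,4,5-trimethoxyphenyl)chroman-4-one], via C6-prenyl cyclohexadienone 14 (not isolated)
Conditions: PhMe (degassed, 0.05 M), 110 °C, sealed silanised tube
Reagents that add atoms: none
Why: Aromatic Claisen rearrangement: the [3,3] shift runs from O5 to the only free ortho carbon C6 (C4a is blocked), inverts the allyl unit so that the 1,1-dimethylallyl ether becomes the 3,3-dimethylallyl (prenyl) group, is accelerated by the gem-dimethyl group so that neutral toluene suffices, and dienone 14 tautomerises to the chelated phenol without any reagent that could open ring C at C2.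

**Compound list**
1 | 2-hydroxy-4,6-dimethoxybenzoic acid | COc1cc(O)c(C(=O)O)c(OC)c1 | starting material
2 | 3,4,5-trimethoxybenzaldehyde | COc1cc(C=O)cc(OC)c1OC | starting material
3 | trimethylsilyl 4,6-dimethoxy-2-(trimethylsilyloxy)benzoate | COc1cc(O[Si](C)(C)C)c(C(=O)O[Si](C)(C)C)c(OC)c1 | intermediate
4 | rac-5,7-dimethoxy-2-(3,4,5-trimethoxyphenyl)-4H-1,3-benzodioxin-4-one | O=C1OC(c2cc(OC)c(OC)c(OC)c2)Oc2cc(OC)cc(OC)c12 | intermediate
5 | rac-5,7-dimethoxy-4-methylidene-2-(3,4,5-trimethoxyphenyl)-4H-1,3-benzodioxine | C=C1OC(c2cc(OC)c(OC)c(OC)c2)Oc2cc(OC)cc(OC)c12 | intermediate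
6 | [2-(1-hydroxyethenyl)-3,5-dimethoxyphenyl](3,4,5-trimethoxybenzylidene)oxonium, paired with the chiral phosphoramidate anion | C=C(O)c1c(OC)cc(OC)cc1[O+]=Cc1cc(OC)c(OC)c(OC)c1 | intermediate
7 | (2S)-5,7-dimethoxy-2-(3,4,5-trimethoxyphenyl)chroman-4-one | COc1cc2c(c(OC)c1)C(=O)C[C@@H](c1cc(OC)c(OC)c(OC)c1)O2 | intermediate
8 | (2S)-5-(dichloroboryloxy)-7-methoxy-2-(3,4,5-trimethoxyphenyl)chroman-4-one (boron chelated by C4=O) | COc1cc2c(c(OB(Cl)Cl)c1)C(=O)C[C@@H](c1cc(OC)c(OC)c(OC)c1)O2 | intermediate
9 | (2S)-5-hydroxy-7-methoxy-2-(3,4,5-trimethoxyphenyl)chroman-4-one | COc1cc2c(c(O)c1)C(=O)C[C@@H](c1cc(OC)c(OC)c(OC)c1)O2 | intermediate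
10 | 2-methylbut-3-yn-2-ol | CC(C)(O)C#C | starting material
11 | 2-methylbut-3-yn-2-yl trifluoroacetate | C#CC(C)(C)OC(=O)C(F)(F)F | intermediate
12 | (2S)-7-methoxy-5-[(2-methylbut-3-yn-2-yl)oxy]-2-(3,4,5-trimethoxyphenyl)chroman-4-one | COc1cc2c(c(OC(C)(C)C#C)c1)C(=O)C[C@@H](c1cc(OC)c(OC)c(OC)c1)O2 | intermediate
13 | (2S)-7-methoxy-5-[(2-methylbut-3-en-2-yl)oxy]-2-(3,4,5-trimethoxyphenyl)chroman-4-one | COc1cc2c(c(OC(C)(C)C=C)c1)C(=O)C[C@@H](c1cc(OC)c(OC)c(OC)c1)O2 | intermediate
14 | (2S)-7-methoxy-6-(3-methylbut-2-en-1-yl)-2-(3,4,5-trimethoxyphenyl)-2,3-dihydro-4H-chromene-4,5(6H)-dione (both C6 epimers) | COC1=CC2=C(C(=O)C1CC=C(C)C)C(=O)C[C@@H](c1cc(OC)c(OC)c(OC)c1)O2 | intermediate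
15 | artoflavanone, (2S)-5-hydroxy-7-methoxy-6-(3-methylbut-2-en-1-yl)-2-(3,4,5-trimethoxyphenyl)chroman-4-one | COc1cc2c(c(O)c1CC=C(C)C)C(=O)C[C@@H](c1cc(OC)c(OC)c(OC)c1)O2 | target

Total step count: 7
Longest linear sequence: 7 steps (1 → 15)

**Steps most likely to fail**

1. Step 3 (bears the label "Proposed new method:").
- What may go wrong: weak facial discrimination in the ion pair, an achiral background shift, or hydrolysis and oligomerisation of the cation.
- Fallback by known chemistry, from 2 back to 7:
  - Claisen–Schmidt condensation of 2 with purchased 2'-hydroxy-4',6'-dimethoxyacetophenone (KOH, EtOH, rt) should give the chalcone (E)-1-(2-hydroxy-4,6-dimethoxyphenyl)-3-(3,4,5-trimethoxyphenyl)prop-2-en-1-one F1.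
  - Oxa-Michael cyclisation (NaOAc, EtOH, reflux, unchanged chalcone recycled) should give rac-5,7-dimethoxy-2-(3,4,5-trimethoxyphenyl)chroman-4-one F2.
  - Kinetic resolution follows, by Noyori-type asymmetric transfer hydrogenation (RuCl(p-cymene)[(R,R)-TsDPEN], HCO2H–Et3N, EtOAc, rt, stopped just past half conversion).
  - This should reduce the (2R)-ketone, for which catalyst and substrate preference coincide, to the cis alcohol (2R,4R)-5,7-dimethoxy-2-(3,4,5-trimethoxyphenyl)chroman-4-ol F3. It should leave 7, which is separated by chromatography.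

2. Step 5.
- What may go wrong: the O5–H···O=C4 chelate makes the phenol a slow nucleophile. The longer the ether and free DBU share the flask, the more ring C opens and recloses through deprotonation at C3, which erodes the configuration at C2.
- Fallback, from 9 directly to 13, without amine base and without step 6:
  - Purchased 2-methylbut-3-en-2-ol is converted (n-BuLi, THF, −78 °C, then Boc2O) into tert-butyl 2-methylbut-3-en-2-yl carbonate F4.
  - A Tsuji–Trost-type decarboxylative O-allylation with zerovalent palladium (Pd(PPh3)4, THF, 0 °C, short reaction time) lets the phenoxide attack the more substituted end of the dimethylallyl palladium cation under kinetic control.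
  - The only base is the tert-butoxide released one equivalent at a time, and the phenol quenches it at once.
  - Isomerisation to the linear prenyl ether on prolonged contact with the catalyst is the process to watch.

3. Step 2.
- What may go wrong: slow addition of the titanium methylidene to a lactone carbonyl that is flanked by the O5 methoxy group and deactivated by three donor oxygens. The enol acetal may also undergo a premature achiral O-to-C shift or hydrolysis on the warm, weakly Lewis acidic titanium residues or on the adsorbent.
- Fallback, from 4 back to 5, by the thionolactone route to enol ethers: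
  - Lawesson's reagent (PhMe, 90–100 °C) should give rac-5,7-dimethoxy-2-(3,4,5-trimethoxyphenyl)-4H-1,3-benzodioxine-4-thione F5.
  - MeLi (THF, −78 °C) adds to the C=S carbon to a thiolate that does not collapse at this temperature. MeI traps it as 5,7-dimethoxy-4-methyl-4-(methylsulfanyl)-2-(3,4,5-trimethoxyphenyl)-4H-1,3-benzodioxine F6.
  - mCPBA (1 equiv, NaHCO3, CH2Cl2, −78 °C) gives 5,7-dimethoxy-4-(methanesulfinyl)-4-methyl-2-(3,4,5-trimethoxyphenyl)-4H-1,3-benzodioxine F7.
  - Gentle warming with Et3N in PhMe eliminates the sulfoxide towards the only β-hydrogens, those of the C4 methyl group, to give 5.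

**Further compounds**
F1 | step 3 | (E)-1-(2-hydroxy-4,6-dimethoxyphenyl)-3-(3,4,5-trimethoxyphenyl)prop-2-en-1-one | COc1cc(O)c(C(=O)/C=C/c2cc(OC)c(OC)c(OC)c2)c(OC)c1
F2 | step 3 | rac-5,7-dimethoxy-2-(3,4,5-trimethoxyphenyl)chroman-4-one | COc1cc2c(c(OC)c1)C(=O)CC(c1cc(OC)c(OC)c(OC)c1)O2
F3 | step 3 | (2R,4R)-5,7-dimethoxy-2-(3,4,5-trimethoxyphenyl)chroman-4-ol | COc1cc2c(c(OC)c1)[C@H](O)C[C@H](c1cc(OC)c(OC)c(OC)c1)O2
F4 | step 5 | tert-butyl 2-methylbut-3-en-2-yl carbonate | C=CC(C)(C)OC(=O)OC(C)(C)C
F5 | step 2 | rac-5,7-dimethoxy-2-(3,4,5-trimethoxyphenyl)-4H-1,3-benzodioxine-4-thione | S=C1OC(c2cc(OC)c(OC)c(OC)c2)Oc2cc(OC)cc(OC)c12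
F6 | step 2 | 5,7-dimethoxy-4-methyl-4-(methylsulfanyl)-2-(3,4,5-trimethoxyphenyl)-4H-1,3-benzodioxine (racemic diastereomers) | CSC1(C)OC(c2cc(OC)c(OC)c(OC)c2)Oc2cc(OC)cc(OC)c12
F7 | step 2 | 5,7-dimethoxy-4-(methanesulfinyl)-4-methyl-2-(3,4,5-trimethoxyphenyl)-4H-1,3-benzodioxine (racemic diastereomers) | CS(=O)C1(C)OC(c2cc(OC)c(OC)c(OC)c2)Oc2cc(OC)cc(OC)c12
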